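The pyran ring (O1–C2–C3–C4–C4a–C8a) is cut at O1–C2 and C3–C4 into an ortho-quinone methide of ring A and an (E)-β-ethoxystyrene carrying ring B. A chiral-phosphoric-acid-catalysed inverse-demand oxa-Diels–Alder reaction closes this ring and sets C3 in one operation. It exploits that C4 is a benzylic CH2 ortho to O1 and para to O7, and that C3 carries the aryl group beside O-bound C2. The precursors are a salicyl alcohol and an aryl enol ether; the C2 ethoxy group is a temporary handle removed by ionic hydrogenation. Both 1,1-dimethylallyl groups follow at the equivalent positions C6 and C5′ by dibromination and branch-selective prenyl–aryl coupling.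

Key step: step 4

Remark on numbering: isoflavan locants are used (O1, C2, C3, C4, C4a, C5–C8, C8a; ring B primed). The target is (3R).
Assumption: the sense of induction of the phosphoric acid in step 4 has to be fixed in the first runs; the route is written with the catalyst enantiomer that forms the (3R) series.

Step 1
Reactants: 1 4-(benzyloxy)-2-hydroxybenzaldehyde
Product: 2 5-(benzyloxy)-2-(hydroxymethyl)phenol
Conditions: NaBH4, MeOH/THF, 0 °C
Reagents that add atoms: none
Why: Borohydride reduction of the aldehyde leaves the phenol and the benzyl ether untouched; the electron-rich salicyl alcohol is used soon after isolation because it self-condenses on storage.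

Step 2
Reactants: 3 4-bromoresorcinol
Product: 4 2,4-bis(benzyloxy)-1-bromobenzene
Conditions: BnBr (2.3 equiv), K2CO3, DMF, 50 °C
Reagents that add atoms: benzyl bromide BrCc1ccccc1
Why: Twofold Williamson etherification; benzyl ethers are chosen because they should survive the Pd couplings, the acids of steps 4 and 5 and NBS, and because as ethers they direct the later bromination.

Step 3
Reactants: 4 2,4-bis(benzyloxy)-1-bromobenzene; 5 (E)-2-(2-ethoxyvinyl)-4,4,5,5-tetramethyl-1,3,2-dioxaborolane
Product: 6 (E)-2,4-bis(benzyloxy)-1-(2-ethoxyvinyl)benzene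
Conditions: Pd(OAc)2/SPhos (cat.), K3PO4, dioxane/H2O, 80 °C; chromatography on Et3N-washed silica
Reagents that add atoms: none
Why: Suzuki–Miyaura coupling of an aryl bromide with an alkenylboronate proceeds with retention of the alkene geometry and should give the geometrically pure (E)-enol ether.

Step 4
Reactants: 2 5-(benzyloxy)-2-(hydroxymethyl)phenol; 6 (E)-2,4-bis(benzyloxy)-1-(2-ethoxyvinyl)benzene (1.4 equiv)
Product: 8 (2S,3R)-7-(benzyloxy)-3-[2,4-bis(benzyloxy)phenyl]-2-ethoxychromane, via o-quinone methide 7 (not isolated)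
Conditions: TRIP (10 mol %, the enantiomer that delivers 3R), 5 Å MS, toluene, 0 °C, slow addition of 2
Reagents that add atoms: none
Why: The phosphoric acid dehydrates salicyl alcohol 2 (ionisation is eased by the para-benzyloxy and ortho-hydroxy groups) to the o-quinone methide 7, which stays hydrogen-bonded to the chiral phosphate and is trapped by the electron-rich enol ether 6 in an inverse-electron-demand oxa-Diels–Alder reaction: the methide carbon C4 bonds to the aryl-bearing enol carbon C3, and the developing ethoxy-stabilised oxocarbenium at C2 is closed by O1. The closest known reaction type is the Brønsted-acid-catalysed enantioselective [4+2] cycloaddition of o-quinone methides generated in situ from o-hydroxybenzyl alcohols with enol ethers, vinyl sulfides and enamides, together with the racemic o-quinone methide/β-alkoxystyrene route to 2-alkoxyisoflavans. The pyran ring is closed by this [4+2] cycloaddition (heterodiene O1=C8a–C4a=C4, dienophile C3=C2), both ring bonds being made in one operation. C3 is set by the catalyst, whose 3,3′-aryl walls should differentiate the two faces of the enol ether as it approaches the bound o-quinone methide; C2 follows from the E geometry by suprafacial addition (trans) and is removed in step 5, so any 2-epimer formed by a stepwise path converges. The step needs regioselectivity (C4 to the carbon β to OEt, secured by oxocarbenium stabilisation through the alkoxy group, which outweighs the benzylic alternative), chemoselectivity over o-quinone methide oligomerisation (slow addition of 2, excess 6) and protection of 6 from hydrolysis by the released water (molecular sieves).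

Step 5
Reactants: 8 (2S,3R)-7-(benzyloxy)-3-[2,4-bis(benzyloxy)phenyl]-2-ethoxychromane
Product: 9 (3R)-7-(benzyloxy)-3-[2,4-bis(benzyloxy)phenyl]chromane
Conditions: Et3SiH, BF3·OEt2, CH2Cl2, −78 °C
Reagents that add atoms: none
Why: Lewis-acid ionisation of the exocyclic C2–OEt bond gives the cyclic oxocarbenium ion, which the silane should reduce (ionic hydrogenation of a lactol ether) faster than H3 can be lost at −78 °C, so C3 is kept; aryl benzyl ethers tolerate BF3 at this temperature.

Step 6
Reactants: 9 (3R)-7-(benzyloxy)-3-[2,4-bis(benzyloxy)phenyl]chromane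
Product: 10 (3R)-7-(benzyloxy)-3-[2,4-bis(benzyloxy)-5-bromophenyl]-6-bromochromane
Conditions: NBS (2.05 equiv), MeCN, −20 to 0 °C, dark
Reagents that add atoms: N-bromosuccinimide O=C1CCC(=O)N1Br
Why: Electrophilic aromatic bromination should occur in each ring para to one ether oxygen and ortho to the other (C6, para to O1; C5′, para to O2′), as in 2,4-dialkoxytoluenes, because C8 and C3′ are flanked by two oxygens and C5 and C6′ are meta to both.

Step 7
Reactants: 10 (3R)-7-(benzyloxy)-3-[2,4-bis(benzyloxy)-5-bromophenyl]-6-bromochromane; 11 4,4,5,5-tetramethyl-2-(3-methylbut-2-en-1-yl)-1,3,2-dioxaborolane (3 equiv)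
Product: 12 (3R)-7-(benzyloxy)-3-[2,4-bis(benzyloxy)-5-(2-methylbut-3-en-2-yl)phenyl]-6-(2-methylbut-3-en-2-yl)chromane
Conditions: Pd–biarylphosphine precatalyst (ligand chosen for γ-selectivity), aq. K3PO4, THF, 40 °C
Reagents that add atoms: none
Why: Twofold ligand-controlled Suzuki–Miyaura coupling of a prenylboronate: SE2′ transmetalation gives the tertiary σ-allylpalladium, and fast reductive elimination should deliver the branched 1,1-dimethylallyl group at both sites without touching C3.

Step 8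
Reactants: 12 (3R)-7-(benzyloxy)-3-[2,4-bis(benzyloxy)-5-(2-methylbut-3-en-2-yl)phenyl]-6-(2-methylbut-3-en-2-yl)chromane
Product: 13 Manuifolin E, 4-[(3R)-7-hydroxy-6-(2-methylbut-3-en-2-yl)chroman-3-yl]-6-(2-methylbut-3-en-2-yl)benzene-1,3-diol
Conditions: BCl3, C6HMe5, CH2Cl2, −78 °C; MeOH quench at −78 °C
Reagents that add atoms: none
Why: Boron trichloride cleaves the three aryl benzyl ethers at low temperature while pentamethylbenzene traps the benzyl cations (Lewis-acid debenzylation with a non-basic cation scavenger), which avoids hydrogenolysis and should spare the two vinyl groups.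

Compound list
1 | 4-(benzyloxy)-2-hydroxybenzaldehyde | O=Cc1ccc(OCc2ccccc2)cc1O | starting material
2 | 5-(benzyloxy)-2-(hydroxymethyl)phenol | OCc1ccc(OCc2ccccc2)cc1O | intermediate
3 | 4-bromoresorcinol (4-bromobenzene-1,3-diol) | Oc1ccc(Br)c(O)c1 | starting material
4 | 2,4-bis(benzyloxy)-1-bromobenzene | Brc1ccc(OCc2ccccc2)cc1OCc1ccccc1 | intermediate
5 | (E)-2-(2-ethoxyvinyl)-4,4,5,5-tetramethyl-1,3,2-dioxaborolane | CCO/C=C/B1OC(C)(C)C(C)(C)O1 | starting material
6 | (E)-2,4-bis(benzyloxy)-1-(2-ethoxyvinyl)benzene | CCO/C=C/c1ccc(OCc2ccccc2)cc1OCc1ccccc1 | intermediate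
7 | 3-(benzyloxy)-6-methylidenecyclohexa-2,4-dien-1-one (o-quinone methide, not isolated) | C=C1C=CC(OCc2ccccc2)=CC1=O | intermediate
8 | (2S,3R)-7-(benzyloxy)-3-[2,4-bis(benzyloxy)phenyl]-2-ethoxychromane | O(Cc1ccccc1)c1ccc2c(c1)O[C@H](OCC)[C@@H](c1ccc(OCc3ccccc3)cc1OCc1ccccc1)C2 | intermediate
9 | (3R)-7-(benzyloxy)-3-[2,4-bis(benzyloxy)phenyl]chromane | O(Cc1ccccc1)c1ccc2c(c1)OC[C@@H](c1ccc(OCc3ccccc3)cc1OCc1ccccc1)C2 | intermediate
10 | (3R)-7-(benzyloxy)-3-[2,4-bis(benzyloxy)-5-bromophenyl]-6-bromochromane | Brc1cc2c(cc1OCc1ccccc1)OC[C@@H](c1cc(Br)c(OCc3ccccc3)cc1OCc1ccccc1)C2 | intermediate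
11 | 4,4,5,5-tetramethyl-2-(3-methylbut-2-en-1-yl)-1,3,2-dioxaborolane (prenylboronic acid pinacol ester) | CC(C)=CCB1OC(C)(C)C(C)(C)O1 | starting material
12 | (3R)-7-(benzyloxy)-3-[2,4-bis(benzyloxy)-5-(2-methylbut-3-en-2-yl)phenyl]-6-(2-methylbut-3-en-2-yl)chromane | C=CC(C)(C)c1cc2c(cc1OCc1ccccc1)OC[C@@H](c1cc(C(C)(C)C=C)c(OCc3ccccc3)cc1OCc1ccccc1)C2 | intermediate
13 | Manuifolin E | C=CC(C)(C)c1cc2c(cc1O)OC[C@@H](c1cc(C(C)(C)C=C)c(O)cc1O)C2 | target

Total step count: 8. Longest linear sequence: 7 steps (3 → 4 → 6 → 8 → 9 → 10 → 12 → 13; steps 2 to 8).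

Steps most likely to fail

1. Step 4. The phosphate may discriminate the two faces poorly, because the o-quinone methide carries no substituent on the methide carbon; an uncatalysed background cycloaddition, oligomerisation of the o-quinone methide or hydrolysis of the enol ether by the released water would also erode the outcome. The fallback sets out from 1 and 6 and comes back at 9. Enol ether 6 is hydrolysed (1 M HCl, THF) to 2-[2,4-bis(benzyloxy)phenyl]acetaldehyde F1, which is oxidised (NaClO2, NaH2PO4, 2-methyl-2-butene) to 2-[2,4-bis(benzyloxy)phenyl]acetic acid F2. Perkin condensation of F2 with salicylaldehyde 1 (Ac2O, Et3N, 120 °C) should give 7-(benzyloxy)-3-[2,4-bis(benzyloxy)phenyl]-2H-chromen-2-one F3. Reduction with DIBAL-H should give (Z)-2-[2,4-bis(benzyloxy)phenyl]-3-[4-(benzyloxy)-2-hydroxyphenyl]prop-2-en-1-ol F4, and Mitsunobu closure (PPh3, DIAD) then gives 7-(benzyloxy)-3-[2,4-bis(benzyloxy)phenyl]-2H-chromene F5. Iridium-catalysed asymmetric hydrogenation of the C3=C4 bond with a chiral phosphine–oxazoline ligand (H2, CH2Cl2), under which benzyl ethers are stable, returns to 9.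

2. Step 7. Branch selectivity may erode through σ–π–σ isomerisation of the allylpalladium, giving linear prenyl groups at one or both sites; the second coupling may stall next to the ortho-benzyloxy groups, and protodebromination may compete. The fallback sets out from 10 and comes back at 12. Twofold Pd-catalysed α-arylation of the lithium enolate of methyl isobutyrate (LiNCy2, Pd(dba)2/P(t-Bu)3, toluene, rt) should give methyl 2-{(3R)-7-(benzyloxy)-3-[2,4-bis(benzyloxy)-5-(1-methoxy-2-methyl-1-oxopropan-2-yl)phenyl]chroman-6-yl}-2-methylpropanoate F6. LiAlH4 reduces it to 2-{(3R)-7-(benzyloxy)-3-[2,4-bis(benzyloxy)-5-(1-hydroxy-2-methylpropan-2-yl)phenyl]chroman-6-yl}-2-methylpropan-1-ol F7, and Dess–Martin oxidation gives 2-{(3R)-7-(benzyloxy)-3-[2,4-bis(benzyloxy)-5-(2-methyl-1-oxopropan-2-yl)phenyl]chroman-6-yl}-2-methylpropanal F8. Wittig methylenation (Ph3P=CH2, THF) returns to 12.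

3. Step 8. The Lewis acid or the HCl formed may cyclise the liberated ortho-(1,1-dimethylallyl)phenols onto their vinyl groups or add to the alkenes, and the hindered ether next to the quaternary carbon may cleave incompletely. The fallback sets out from 9 and comes back at 13; it changes the protecting groups before any alkene is present. Hydrogenolysis of 9 (H2, Pd/C, EtOAc/MeOH) gives 4-[(3R)-7-hydroxychroman-3-yl]benzene-1,3-diol F9, and silylation (TBSCl, imidazole, DMF) gives (3R)-7-(tert-butyldimethylsilyloxy)-3-[2,4-bis(tert-butyldimethylsilyloxy)phenyl]chromane F10. NBS dibromination as in step 6 should give (3R)-6-bromo-3-[5-bromo-2,4-bis(tert-butyldimethylsilyloxy)phenyl]-7-(tert-butyldimethylsilyloxy)chromane F11, and the coupling of step 7 with 11 gives (3R)-7-(tert-butyldimethylsilyloxy)-3-[2,4-bis(tert-butyldimethylsilyloxy)-5-(2-methylbut-3-en-2-yl)phenyl]-6-(2-methylbut-3-en-2-yl)chromane F12. TBAF (THF, 0 °C) then gives 13 under non-acidic conditions.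

Further compounds
F1 | step 4 | 2-[2,4-bis(benzyloxy)phenyl]acetaldehyde | O=CCc1ccc(OCc2ccccc2)cc1OCc1ccccc1
F2 | step 4 | 2-[2,4-bis(benzyloxy)phenyl]acetic acid | OC(=O)Cc1ccc(OCc2ccccc2)cc1OCc1ccccc1
F3 | step 4 | 7-(benzyloxy)-3-[2,4-bis(benzyloxy)phenyl]-2H-chromen-2-one | O=C1Oc2cc(OCc3ccccc3)ccc2C=C1c1ccc(OCc2ccccc2)cc1OCc1ccccc1
F4 | step 4 | (Z)-2-[2,4-bis(benzyloxy)phenyl]-3-[4-(benzyloxy)-2-hydroxyphenyl]prop-2-en-1-ol | OC/C(=C\c1ccc(OCc2ccccc2)cc1O)c1ccc(OCc2ccccc2)cc1OCc1ccccc1
F5 | step 4 | 7-(benzyloxy)-3-[2,4-bis(benzyloxy)phenyl]-2H-chromene | O(Cc1ccccc1)c1ccc2C=C(c3ccc(OCc4ccccc4)cc3OCc3ccccc3)COc2c1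
F6 | step 7 | methyl 2-{(3R)-7-(benzyloxy)-3-[2,4-bis(benzyloxy)-5-(1-methoxy-2-methyl-1-oxopropan-2-yl)phenyl]chroman-6-yl}-2-methylpropanoate | COC(=O)C(C)(C)c1cc2c(cc1OCc1ccccc1)OC[C@@H](c1cc(C(C)(C)C(=O)OC)c(OCc3ccccc3)cc1OCc1ccccc1)C2
F7 | step 7 | 2-{(3R)-7-(benzyloxy)-3-[2,4-bis(benzyloxy)-5-(1-hydroxy-2-methylpropan-2-yl)phenyl]chroman-6-yl}-2-methylpropan-1-ol | OCC(C)(C)c1cc2c(cc1OCc1ccccc1)OC[C@@H](c1cc(C(C)(C)CO)c(OCc3ccccc3)cc1OCc1ccccc1)C2
F8 | step 7 | 2-{(3R)-7-(benzyloxy)-3-[2,4-bis(benzyloxy)-5-(2-methyl-1-oxopropan-2-yl)phenyl]chroman-6-yl}-2-methylpropanal | O=CC(C)(C)c1cc2c(cc1OCc1ccccc1)OC[C@@H](c1cc(C(C)(C)C=O)c(OCc3ccccc3)cc1OCc1ccccc1)C2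
F9 | step 8 | 4-[(3R)-7-hydroxychroman-3-yl]benzene-1,3-diol | Oc1ccc2c(c1)OC[C@@H](c1ccc(O)cc1O)C2
F10 | step 8 | (3R)-7-(tert-butyldimethylsilyloxy)-3-[2,4-bis(tert-butyldimethylsilyloxy)phenyl]chromane | CC(C)(C)[Si](C)(C)Oc1ccc2c(c1)OC[C@@H](c1ccc(O[Si](C)(C)C(C)(C)C)cc1O[Si](C)(C)C(C)(C)C)C2
F11 | step 8 | (3R)-6-bromo-3-[5-bromo-2,4-bis(tert-butyldimethylsilyloxy)phenyl]-7-(tert-butyldimethylsilyloxy)chromane | Brc1cc2c(cc1O[Si](C)(C)C(C)(C)C)OC[C@@H](c1cc(Br)c(O[Si](C)(C)C(C)(C)C)cc1O[Si](C)(C)C(C)(C)C)C2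
F12 | step 8 | (3R)-7-(tert-butyldimethylsilyloxy)-3-[2,4-bis(tert-butyldimethylsilyloxy)-5-(2-methylbut-3-en-2-yl)phenyl]-6-(2-methylbut-3-en-2-yl)chromane | C=CC(C)(C)c1cc2c(cc1O[Si](C)(C)C(C)(C)C)OC[C@@H](c1cc(C(C)(C)C=C)c(O[Si](C)(C)C(C)(C)C)cc1O[Si](C)(C)C(C)(C)C)C2
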